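**Plan**

1. Feature used: in the 1,2,4-trisubstituted ether ring (ring A) of the biaryl, the oxygen-bearing carbon C2 and the neighbouring carbon C1 that carries the phenol ring map onto the two sp carbons of an aryl alkynyl ether of the eudesmane C4 oxygen. Ring carbons C3–C6 (C5 is the allyl-bearing carbon para to oxygen) map onto C3–C6 of methyl coumalate, whose ester sits at the future allyl position.
2. Retrosynthetic cuts, in order: the two O–Si bonds; the ArCH2–CH=CH2 bond on ring A (back to a benzylic bromide and then a methyl benzoate); ring bonds C2–C3 and C1–C6 of ring A (cycloaddition with loss of CO2); the C(sp)–aryl bond; the O–C(sp) bond at the C4 oxygen.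
3. Forward: β-eudesmol → O11 silyl ether → 4α,15-epoxide → 4α-ol → dichlorovinyl ether → lithium and zinc alkynyl ethers → coupling with silylated 2-allyl-4-iodophenol (from 4-iodophenol by O-allylation and Claisen rearrangement) → benzannulation with methyl coumalate → ester to allyl → desilylation.
4. Rings: both decalin rings come intact from β-eudesmol and the phenol ring from 4-iodophenol; ring A is the only ring built, in step 9.
5. Stereochemistry: C5, C7 and C10 are those of natural (+)-β-eudesmol and are never touched; C4 is set by α-face epoxidation (step 2) and kept through hydride opening at C15; no later step breaks a bond at C4.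

Key step: step 9

Remark: the SMILES places the aryloxy group on the α (equatorial) face of C4 with the C4 methyl β, and C5, C7 and C10 as in natural (+)-β-eudesmol (5α-H, 7β-hydroxyisopropyl, 10β-methyl), so commercial (+)-β-eudesmol is taken as the single-enantiomer source of the decalin.

**Route**

Step 1
Reactants: 1 β-eudesmol
Product: 2 11-(triethylsilyloxy)eudesm-4(15)-ene
Conditions: Et3SiOTf, 2,6-lutidine, CH2Cl2, −78 to 0 °C
Reagents that add atoms: triethylsilyl triflate, CC[Si](CC)(CC)OS(=O)(=O)C(F)(F)F
Why: Silylation of a tertiary alcohol with a silyl triflate and a hindered pyridine base is routine and masks O11, so that later only the C4 oxygen can form an alkoxide.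

Step 2
Reactants: 2 11-(triethylsilyloxy)eudesm-4(15)-ene
Product: 3 4α,15-epoxy-11-(triethylsilyloxy)eudesmane
Conditions: mCPBA, NaHCO3, CH2Cl2, 0 °C
Reagents that add atoms: meta-chloroperbenzoic acid, O=C(OO)c1cccc(Cl)c1
Why: Prilezhaev epoxidation of the exocyclic 1,1-disubstituted alkene should occur from the α face, because the β (axial) face at C4 is screened by the syn-axial C10 methyl group, which places the new C4–O bond α (equatorial).

Step 3
Reactants: 3 4α,15-epoxy-11-(triethylsilyloxy)eudesmane
Product: 4 11-(triethylsilyloxy)eudesman-4α-ol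
Conditions: LiAlH4, THF, 0 to 50 °C
Reagents that add atoms: none
Why: Hydride opening of the epoxide (SN2) occurs at the unsubstituted C15, so the C4–O bond and its α configuration are retained, and the hindered tertiary silyl ether is inert to LiAlH4.

Step 4
Reactants: 4 11-(triethylsilyloxy)eudesman-4α-ol; 5 trichloroethylene
Product: 6 4α-[(E)-1,2-dichlorovinyloxy]-11-(triethylsilyloxy)eudesmane
Conditions: KH, THF, 0 to 25 °C; then 5, −50 to 25 °C
Reagents that add atoms: none
Why: The potassium alkoxide dehydrochlorinates trichloroethylene to dichloroacetylene and then adds anti across it (alkoxide addition to a haloalkyne), a sequence that accepts tertiary alkoxides such as tert-butoxide and gives the (E)-dichlorovinyl ether.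

Step 5
Reactants: 7 4-iodophenol
Product: 8 allyl 4-iodophenyl ether
Conditions: allyl bromide, K2CO3, acetone, reflux
Reagents that add atoms: allyl bromide, C=CCBr
Why: Williamson ether synthesis of a phenoxide with a reactive allylic bromide is reliable and leaves the aryl iodide untouched.

Step 6
Reactants: 8 allyl 4-iodophenyl ether
Product: 10 2-allyl-4-iodophenol, via dienone 9 (not isolated)
Conditions: PhNEt2, 195 °C
Reagents that add atoms: none
Why: The aromatic Claisen rearrangement ([3,3]-sigmatropic shift, then tautomerisation of the dienone) delivers the allyl group to one of the two equivalent ortho positions, and the C–I bond withstands metal-free heating.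

Step 7
Reactants: 10 2-allyl-4-iodophenol
Product: 11 tert-butyl(2-allyl-4-iodophenoxy)dimethylsilane
Conditions: t-BuMe2SiCl, imidazole, DMF, 25 °C
Reagents that add atoms: tert-butyldimethylsilyl chloride, CC(C)(C)[Si](C)(C)Cl
Why: Imidazole-promoted silylation protects the phenol, whose acidic proton would otherwise quench the alkynylzinc reagent of the next step.

Step 8
Reactants: 6 4α-[(E)-1,2-dichlorovinyloxy]-11-(triethylsilyloxy)eudesmane; 11 tert-butyl(2-allyl-4-iodophenoxy)dimethylsilane
Product: 15 4α-[2-(3-allyl-4-tert-butyldimethylsilyloxyphenyl)ethynyloxy]-11-(triethylsilyloxy)eudesmane, via chloroalkynyl ether 12 (not isolated), via lithium alkynyl ether 13 (not isolated), via alkynylzinc chloride 14 (not isolated)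
Conditions: n-BuLi (2.1 equiv), THF, −78 to −40 °C; ZnCl2, −40 to 0 °C; 11, Pd(PPh3)4 (5 mol%), 20 °C; chromatography on Et3N-deactivated SiO2 below 20 °C
Reagents that add atoms: none
Why: Deprotonation with loss of LiCl gives the chloroalkyne, chlorine–lithium exchange gives the lithium alkynyl ether, and transmetalation to zinc allows a Negishi coupling with the aryl iodide on the zerovalent palladium catalyst Pd(PPh3)4 at 20 °C, a temperature at which the tertiary alkynyl ether should not yet fragment by retro-ene reaction.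

Step 9
Reactants: 15 4α-[2-(3-allyl-4-tert-butyldimethylsilyloxyphenyl)ethynyloxy]-11-(triethylsilyloxy)eudesmane; 16 methyl coumalate
Product: 18 methyl 3-(3-allyl-4-tert-butyldimethylsilyloxyphenyl)-4-[11-(triethylsilyloxy)eudesman-4α-yloxy]benzoate, via bridged lactone 17 (not isolated)
Conditions: 16 (3 equiv), CH2Cl2 (2 M), 10 kbar, 25 °C; then 1 bar, 25 °C
Reagents that add atoms: none
Why: The electron-rich alkynyl ether 15 and the electron-poor 2-pyrone 16 should combine in an inverse-electron-demand Diels–Alder reaction across C3 and C6 of the pyrone to give the 2-oxabicyclo[2.2.2]octadienone 17, which loses CO2 by retro-Diels–Alder reaction at room temperature to leave the benzoate ring. The closest known reaction type is the Diels–Alder/decarboxylation benzannulation of methyl coumalate with alkoxyalkynes, ynamines and ketene acetals. The one new ring, the six-membered arene that carries the ether oxygen, is closed by an intermolecular [4+2] cycloaddition that forms both ring C–C bonds in one event and is then aromatised by cycloreversion; no stereocentre is created, and both bridgehead configurations of 17 converge on the same product. The step needs regioselectivity (ester para to the ether oxygen, silyloxyaryl ring ortho to it), which is secured by pairing the nucleophilic aryl-bearing β-carbon of the alkynyl ether with the most electrophilic pyrone carbon C6, so that the oxygen-bearing carbon bonds to C3. It also needs the cycloaddition to outrun retro-ene loss of alkene from the tertiary alkynyl ether: pressure at 25 °C accelerates the bimolecular addition (negative activation volume) and disfavours fragmentation, and the unactivated allyl alkene does not react with 16 at this temperature.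

Step 10
Reactants: 18 methyl 3-(3-allyl-4-tert-butyldimethylsilyloxyphenyl)-4-[11-(triethylsilyloxy)eudesman-4α-yloxy]benzoate
Product: 19 {3-(3-allyl-4-tert-butyldimethylsilyloxyphenyl)-4-[11-(triethylsilyloxy)eudesman-4α-yloxy]phenyl}methanol
Conditions: i-Bu2AlH, CH2Cl2, −78 to 0 °C; aq Rochelle salt
Reagents that add atoms: none
Why: Hydride reduction of the methyl ester with excess i-Bu2AlH gives the benzylic alcohol, while both silyl ethers, the alkenes and the aryl ether are inert.

Step 11
Reactants: 19 {3-(3-allyl-4-tert-butyldimethylsilyloxyphenyl)-4-[11-(triethylsilyloxy)eudesman-4α-yloxy]phenyl}methanol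
Product: 20 4α-{[3'-allyl-5-(bromomethyl)-4'-(tert-butyldimethylsilyloxy)biphenyl-2-yl]oxy}-11-(triethylsilyloxy)eudesmane
Conditions: CBr4, PPh3, 2,6-lutidine, CH2Cl2, 0 °C
Reagents that add atoms: carbon tetrabromide, BrC(Br)(Br)Br
Why: The Appel bromination converts the primary benzylic alcohol under neutral, buffered conditions, so the acid-labile tertiary alkyl aryl ether and the silyl ethers are never exposed to HBr.

Step 12
Reactants: 20 4α-{[3'-allyl-5-(bromomethyl)-4'-(tert-butyldimethylsilyloxy)biphenyl-2-yl]oxy}-11-(triethylsilyloxy)eudesmane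
Product: 21 4α-{[3',5-diallyl-4'-(tert-butyldimethylsilyloxy)biphenyl-2-yl]oxy}-11-(triethylsilyloxy)eudesmane
Conditions: CH2=CHMgBr, CuI (10 mol%), THF, −40 to 0 °C
Reagents that add atoms: vinylmagnesium bromide, C=C[Mg]Br
Why: Copper-catalysed Grignard cross-coupling (SN2 displacement of the benzylic bromide by a vinylcuprate) forms the ArCH2–CH=CH2 bond at low temperature without moving the double bond into conjugation.

Step 13
Reactants: 21 4α-{[3',5-diallyl-4'-(tert-butyldimethylsilyloxy)biphenyl-2-yl]oxy}-11-(triethylsilyloxy)eudesmane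
Product: 22 4α-[(3',5-diallyl-4'-hydroxybiphenyl-2-yl)oxy]eudesman-11-ol
Conditions: Bu4NF, THF, 0 to 45 °C
Reagents that add atoms: none
Why: Fluoride-induced desilylation frees the phenol at once and the tertiary 11-alcohol on gentle warming under non-acidic conditions, which spare the tertiary alkyl aryl ether and both allyl groups.

**Compound list**

1 | β-eudesmol (eudesm-4(15)-en-11-ol; 5α-H, 7β-hydroxyisopropyl, 10β-methyl) | C=C1CCC[C@]2(C)CC[C@@H](C(C)(C)O)C[C@H]21 | starting material
2 | 11-(triethylsilyloxy)eudesm-4(15)-ene | C=C1CCC[C@]2(C)CC[C@@H](C(C)(C)O[Si](CC)(CC)CC)C[C@H]21 | intermediate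
3 | 4α,15-epoxy-11-(triethylsilyloxy)eudesmane (epoxide oxygen α) | O1[C@]2(C1)CCC[C@]3(C)CC[C@@H](C(C)(C)O[Si](CC)(CC)CC)C[C@H]32 | intermediate
4 | 11-(triethylsilyloxy)eudesman-4α-ol (4α-OH, 4β-methyl) | O[C@]1(C)CCC[C@]2(C)CC[C@@H](C(C)(C)O[Si](CC)(CC)CC)C[C@H]21 | intermediate
5 | trichloroethylene | ClC=C(Cl)Cl | starting material
6 | 4α-[(E)-1,2-dichlorovinyloxy]-11-(triethylsilyloxy)eudesmane | Cl/C=C(Cl)\O[C@]1(C)CCC[C@]2(C)CC[C@@H](C(C)(C)O[Si](CC)(CC)CC)C[C@H]21 | intermediate
7 | 4-iodophenol | Oc1ccc(I)cc1 | starting material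
8 | allyl 4-iodophenyl ether | C=CCOc1ccc(I)cc1 | intermediate
9 | 6-allyl-4-iodocyclohexa-2,4-dien-1-one (racemic, not isolated) | C=CCC1C=C(I)C=CC1=O | intermediate
10 | 2-allyl-4-iodophenol | C=CCc1cc(I)ccc1O | intermediate
11 | tert-butyl(2-allyl-4-iodophenoxy)dimethylsilane | C=CCc1cc(I)ccc1O[Si](C)(C)C(C)(C)C | intermediate
12 | 4α-(chloroethynyloxy)-11-(triethylsilyloxy)eudesmane (not isolated) | ClC#CO[C@]1(C)CCC[C@]2(C)CC[C@@H](C(C)(C)O[Si](CC)(CC)CC)C[C@H]21 | intermediate
13 | lithium 2-[11-(triethylsilyloxy)eudesman-4α-yloxy]ethynide (not isolated) | [Li]C#CO[C@]1(C)CCC[C@]2(C)CC[C@@H](C(C)(C)O[Si](CC)(CC)CC)C[C@H]21 | intermediate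
14 | {2-[11-(triethylsilyloxy)eudesman-4α-yloxy]ethynyl}zinc chloride (not isolated) | Cl[Zn]C#CO[C@]1(C)CCC[C@]2(C)CC[C@@H](C(C)(C)O[Si](CC)(CC)CC)C[C@H]21 | intermediate
15 | 4α-[2-(3-allyl-4-tert-butyldimethylsilyloxyphenyl)ethynyloxy]-11-(triethylsilyloxy)eudesmane | C=CCc1cc(C#CO[C@]2(C)CCC[C@]3(C)CC[C@@H](C(C)(C)O[Si](CC)(CC)CC)C[C@H]32)ccc1O[Si](C)(C)C(C)(C)C | intermediate
16 | methyl coumalate (methyl 2-oxo-2H-pyran-5-carboxylate) | COC(=O)c1ccc(=O)oc1 | starting material
17 | methyl 7-(3-allyl-4-tert-butyldimethylsilyloxyphenyl)-3-oxo-8-[11-(triethylsilyloxy)eudesman-4α-yloxy]-2-oxabicyclo[2.2.2]octa-5,7-diene-6-carboxylate (both bridgehead configurations, not isolated) | COC(=O)C1=CC2C(=O)OC1C(c3ccc(O[Si](C)(C)C(C)(C)C)c(CC=C)c3)=C2O[C@]4(C)CCC[C@]5(C)CC[C@@H](C(C)(C)O[Si](CC)(CC)CC)C[C@H]54 | intermediate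
18 | methyl 3-(3-allyl-4-tert-butyldimethylsilyloxyphenyl)-4-[11-(triethylsilyloxy)eudesman-4α-yloxy]benzoate | COC(=O)c1ccc(O[C@]2(C)CCC[C@]3(C)CC[C@@H](C(C)(C)O[Si](CC)(CC)CC)C[C@H]32)c(-c2ccc(O[Si](C)(C)C(C)(C)C)c(CC=C)c2)c1 | intermediate
19 | {3-(3-allyl-4-tert-butyldimethylsilyloxyphenyl)-4-[11-(triethylsilyloxy)eudesman-4α-yloxy]phenyl}methanol | OCc1ccc(O[C@]2(C)CCC[C@]3(C)CC[C@@H](C(C)(C)O[Si](CC)(CC)CC)C[C@H]32)c(-c2ccc(O[Si](C)(C)C(C)(C)C)c(CC=C)c2)c1 | intermediate
20 | 4α-{[3'-allyl-5-(bromomethyl)-4'-(tert-butyldimethylsilyloxy)biphenyl-2-yl]oxy}-11-(triethylsilyloxy)eudesmane | BrCc1ccc(O[C@]2(C)CCC[C@]3(C)CC[C@@H](C(C)(C)O[Si](CC)(CC)CC)C[C@H]32)c(-c2ccc(O[Si](C)(C)C(C)(C)C)c(CC=C)c2)c1 | intermediate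
21 | 4α-{[3',5-diallyl-4'-(tert-butyldimethylsilyloxy)biphenyl-2-yl]oxy}-11-(triethylsilyloxy)eudesmane | C=CCc1ccc(O[C@]2(C)CCC[C@]3(C)CC[C@@H](C(C)(C)O[Si](CC)(CC)CC)C[C@H]32)c(-c2ccc(O[Si](C)(C)C(C)(C)C)c(CC=C)c2)c1 | intermediate
22 | 4α-[(3',5-diallyl-4'-hydroxybiphenyl-2-yl)oxy]eudesman-11-ol (CNP0219722.1) | C=CCc1ccc(O[C@]2(C)CCC[C@]3(C)CC[C@@H](C(C)(C)O)C[C@H]32)c(-c2ccc(O)c(CC=C)c2)c1 | target

**Count**

Total step count: 13.
Longest linear sequence: 10 steps (steps 1–4 and 8–13, from β-eudesmol 1); the aryl iodide branch (steps 5–7) has 3 steps.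

**Steps most likely to fail**

1. Step 9. The cycloaddition may be outpaced by retro-ene fragmentation of the tertiary alkynyl ether (loss of the decalin as an alkene with ketene formation), by acid-catalysed hydration of the alkynyl ether, or be slowed by the aryl substituent on the alkyne. The fallback forms the aryl ether bond by nucleophilic aromatic substitution instead of building ring A; it sets out from 4 and 11 and comes back to the route at 19.
   - The potassium alkoxide of 4 (KH, THF) is treated with 3-bromo-4-fluorobenzaldehyde in DMF at 0 to 25 °C to give, by SNAr displacement of fluoride, 3-bromo-4-[11-(triethylsilyloxy)eudesman-4α-yloxy]benzaldehyde F1.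
   - Iodide 11 is converted by Miyaura borylation (bis(pinacolato)diboron, PdCl2(dppf), KOAc, dioxane, 80 °C) into 2-(3-allyl-4-tert-butyldimethylsilyloxyphenyl)-4,4,5,5-tetramethyl-1,3,2-dioxaborolane F2.
   - Suzuki–Miyaura coupling of the two (Pd(OAc)2, SPhos, K3PO4, toluene/water, 70 °C) should give 3-(3-allyl-4-tert-butyldimethylsilyloxyphenyl)-4-[11-(triethylsilyloxy)eudesman-4α-yloxy]benzaldehyde F3.
   - NaBH4 in THF/MeOH at 0 °C reduces this aldehyde to 19.

2. Step 8. Proto-demetalation or hydrolysis of the alkynyl metal species, halogen–metal exchange on the aryl iodide by residual butyllithium, or thermal fragmentation of the product during a slow coupling may erode the sequence. The fallback sets out from 6 and comes back at 15. Compound 6 is converted as before into the lithium alkynyl ether 13, which is quenched with water at −78 °C to give the neutral terminal alkyne 4α-(ethynyloxy)-11-(triethylsilyloxy)eudesmane F4. This is purified cold and joined to 11 by Sonogashira coupling (PdCl2(PPh3)2, CuI, i-Pr2NH, THF, 20 °C), which replaces the stoichiometric organozinc by a catalytically formed copper acetylide and gives 15.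

3. Step 12. Ionisation of the electron-rich benzylic bromide, Wurtz-type homocoupling to a bibenzyl, or halogen–magnesium exchange may compete with the displacement. The fallback sets out from 19 and comes back at 21. Alcohol 19 is converted under Appel-type conditions (N-chlorosuccinimide, PPh3, CH2Cl2, 0 °C) into the more robust 4α-{[3'-allyl-4'-(tert-butyldimethylsilyloxy)-5-(chloromethyl)biphenyl-2-yl]oxy}-11-(triethylsilyloxy)eudesmane F5. This is vinylated by a neutral Migita–Kosugi–Stille coupling with tributyl(vinyl)stannane (Pd(PPh3)4, toluene, 80 °C) to give 21.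

**Further compounds**

F1 | step 9 | 3-bromo-4-[11-(triethylsilyloxy)eudesman-4α-yloxy]benzaldehyde | O=Cc1ccc(O[C@]2(C)CCC[C@]3(C)CC[C@@H](C(C)(C)O[Si](CC)(CC)CC)C[C@H]32)c(Br)c1
F2 | step 9 | 2-(3-allyl-4-tert-butyldimethylsilyloxyphenyl)-4,4,5,5-tetramethyl-1,3,2-dioxaborolane | C=CCc1cc(B2OC(C)(C)C(C)(C)O2)ccc1O[Si](C)(C)C(C)(C)C
F3 | step 9 | 3-(3-allyl-4-tert-butyldimethylsilyloxyphenyl)-4-[11-(triethylsilyloxy)eudesman-4α-yloxy]benzaldehyde | O=Cc1ccc(O[C@]2(C)CCC[C@]3(C)CC[C@@H](C(C)(C)O[Si](CC)(CC)CC)C[C@H]32)c(-c2ccc(O[Si](C)(C)C(C)(C)C)c(CC=C)c2)c1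
F4 | step 8 | 4α-(ethynyloxy)-11-(triethylsilyloxy)eudesmane | C#CO[C@]1(C)CCC[C@]2(C)CC[C@@H](C(C)(C)O[Si](CC)(CC)CC)C[C@H]21
F5 | step 12 | 4α-{[3'-allyl-4'-(tert-butyldimethylsilyloxy)-5-(chloromethyl)biphenyl-2-yl]oxy}-11-(triethylsilyloxy)eudesmane | ClCc1ccc(O[C@]2(C)CCC[C@]3(C)CC[C@@H](C(C)(C)O[Si](CC)(CC)CC)C[C@H]32)c(-c2ccc(O[Si](C)(C)C(C)(C)C)c(CC=C)c2)c1
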